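**Retrosynthetic overview**
- Feature: the C4a=C8a bond shared by rings A and C is read as the C=C of a ring-C 2,3-dihydropyran-4-one. C5-C6-C7-C8, with oxygen on C5 and C7, is read as a butadiene with two oxygens on one terminus and one on its C3.
- Key disconnection: C4a-C5 and C8-C8a. A [4+2] addition of a side-chain-bearing vinylketene acetal to a 5-sulfinyl dihydropyranone is followed by loss of PhSOH and MeOH. Ring order: B (bought), then C, then A.
- Dienophile: O1-C8a by aminomethylenation and ring closure, C4-C4a by acylation of lithiated methyl phenyl sulfoxide, and C2-C3 by an auxiliary-controlled anti glycolate aldol that sets both stereocentres.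
- Diene: the C7-O bond is made on methyl but-2-ynoate by oxa-Michael addition of an allylic alcohol obtained from prenyl acetate by E-selective allylic oxidation. Gamma-deprotonation and O-silylation follow.
- Finish: one global desilylation.

Key step: step 12

Assumption: flavonoid numbering (O1, C2, C3, C4, C4a, C5 to C8, C8a, primes for ring B) is used for these atoms in all precursors, and every sulfoxide is carried as a mixture of sulfur epimers because sulfur is lost in the key step (TBS = tert-butyldimethylsilyl, TMS = trimethylsilyl).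

Step 1
Reactants: 1 4-hydroxybenzaldehyde
Product: 2 4-(tert-butyldimethylsilyloxy)benzaldehyde
Conditions: TBSCl, imidazole, DMF, 0 °C to rt
Reagents that add atoms: tert-butyldimethylsilyl chloride, CC(C)(C)[Si](C)(C)Cl
Why: Imidazole-promoted O-silylation of a phenol, which masks the acidic 4'-OH through all carbanion steps and comes off only at the end.

Step 2
Reactants: 3 (tert-butyldimethylsilyloxy)acetic acid; 4 (S)-4-benzyloxazolidin-2-one
Product: 5 (S)-4-benzyl-3-[(tert-butyldimethylsilyloxy)acetyl]oxazolidin-2-one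
Conditions: N,N'-dicyclohexylcarbodiimide (DCC), 4-(dimethylamino)pyridine (cat.), CH2Cl2, 0 °C to rt
Reagents that add atoms: none
Why: Carbodiimide-mediated N-acylation (Steglich-type coupling) of the oxazolidinone, a mild route to the glycolyl imide that leaves the silyl ether and the auxiliary stereocentre untouched.

Step 3
Reactants: 5 (S)-4-benzyl-3-[(tert-butyldimethylsilyloxy)acetyl]oxazolidin-2-one; 2 4-(tert-butyldimethylsilyloxy)benzaldehyde
Product: 6 (S)-4-benzyl-3-{(2R,3R)-2-(tert-butyldimethylsilyloxy)-3-[4-(tert-butyldimethylsilyloxy)phenyl]-3-(trimethylsilyloxy)propanoyl}oxazolidin-2-one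
Conditions: MgCl2 (0.2 equiv), Et3N, TMSCl, EtOAc, rt; non-acidic work-up, Et3N-deactivated SiO2
Reagents that add atoms: trimethylsilyl chloride, C[Si](C)(C)Cl
Why: Evans-type MgCl2-catalysed direct anti aldol, in which soft enolisation gives the magnesium-chelated Z-enolate, its face opposite the benzyl group (the face used in auxiliary-controlled alkylations) adds to the non-enolisable aldehyde through a boat-like transition state so that C3 should be set R and C2 R (anti), and TMSCl traps the aldolate, which permits turnover and leaves the benzylic oxygen with a temporary group distinct from the C3 OTBS.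

Step 4
Reactants: 6 anti aldol TMS ether
Product: 7 S-ethyl (2R,3R)-2-(tert-butyldimethylsilyloxy)-3-[4-(tert-butyldimethylsilyloxy)phenyl]-3-(trimethylsilyloxy)propanethioate
Conditions: EtSH, n-BuLi, THF, 0 °C
Reagents that add atoms: ethanethiol, CCS
Why: Thiolate transacylation of the imide, in which the soft and weakly basic LiSEt attacks the exocyclic carbonyl even of hindered acyl groups, releases the auxiliary for reuse and gives an acyl donor reactive enough for step 5 without touching C3-H or the silyl ethers.

Step 5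
Reactants: 7 S-ethyl thioester; 8 methyl phenyl sulfoxide (racemic)
Product: 9 (3R,4R)-3-(tert-butyldimethylsilyloxy)-4-[4-(tert-butyldimethylsilyloxy)phenyl]-1-(phenylsulfinyl)-4-(trimethylsilyloxy)butan-2-one (both sulfur epimers)
Conditions: 8 (2.3 equiv), LiN(iPr)2 (2.2 equiv), THF, -78 °C; then 7, -78 to -40 °C; aq NH4Cl
Reagents that add atoms: none
Why: Claisen-type C-acylation of an alpha-sulfinyl carbanion, in which the second equivalent of carbanion converts the beta-keto sulfoxide at once into its enolate at C4a and so shields the ketone from over-addition and C3 from epimerisation.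

Step 6
Reactants: 9 beta-keto sulfoxide
Product: 11 (2R,3R)-3-(tert-butyldimethylsilyloxy)-2-[4-(tert-butyldimethylsilyloxy)phenyl]-5-(phenylsulfinyl)-2,3-dihydro-4H-pyran-4-one (both sulfur epimers), via enaminone 10 (not isolated)
Conditions: Me2NCH(OMe)2, toluene, 40 °C; concentrate; AcOH-THF-H2O, rt
Reagents that add atoms: N,N-dimethylformamide dimethyl acetal, COC(OC)N(C)C
Why: Aminomethylenation of the active methylene by the amide acetal gives a push-pull enaminone, and aqueous acetic acid then removes only the labile benzylic TMS ether, so that the freed C2-OH adds to the aminomethylene carbon (6-endo-trig addition-elimination with loss of Me2NH) and closes ring C through O1-C8a with C2 and C3 untouched, the C3 oxygen being unable to compete because it stays silylated.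

Step 7
Reactants: 12 prenyl acetate (3-methylbut-2-en-1-yl acetate)
Product: 13 (E)-4-hydroxy-3-methylbut-2-en-1-yl acetate
Conditions: SeO2 (0.1 equiv), t-BuOOH, CH2Cl2, 0 °C to rt
Reagents that add atoms: tert-butyl hydroperoxide, CC(C)(C)OO
Why: Riley-type allylic oxidation with catalytic SeO2, whose ene and [2,3]-sigmatropic sequence attacks the methyl group trans to the chain of a trisubstituted alkene and should therefore deliver the E-allylic alcohol.

Step 8
Reactants: 13 (E)-4-hydroxy-3-methylbut-2-en-1-yl acetate
Product: 14 (E)-4-(tert-butyldimethylsilyloxy)-3-methylbut-2-en-1-yl acetate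
Conditions: TBSCl, imidazole, CH2Cl2, rt
Reagents that add atoms: tert-butyldimethylsilyl chloride, CC(C)(C)[Si](C)(C)Cl
Why: Standard silylation of a primary allylic alcohol, which gives the side-chain hydroxyl the same fluoride-labile group as the other hydroxyls.

Step 9
Reactants: 14 (E)-4-(tert-butyldimethylsilyloxy)-3-methylbut-2-en-1-yl acetate
Product: 15 (E)-4-(tert-butyldimethylsilyloxy)-3-methylbut-2-en-1-ol
Conditions: K2CO3 (0.2 equiv), MeOH, 0 °C
Reagents that add atoms: none
Why: Base-catalysed methanolysis (transesterification) of the primary acetate, to which the primary TBS ether and the alkene geometry are inert.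

Step 10
Reactants: 15 (E)-4-(tert-butyldimethylsilyloxy)-3-methylbut-2-en-1-ol; 16 methyl but-2-ynoate
Product: 17 methyl (E)-3-{[(E)-4-(tert-butyldimethylsilyloxy)-3-methylbut-2-en-1-yl]oxy}but-2-enoate
Conditions: PMe3 (0.15 equiv), CH2Cl2, 0 °C to rt
Reagents that add atoms: none
Why: Trialkylphosphine-catalysed oxa-Michael addition, in which PMe3 adds to the ynoate to give a basic zwitterion that deprotonates 15, the alkoxide adds at C3 of the ynoate and PMe3 is expelled to leave the favoured E-enol ether, while the acid-free room-temperature medium avoids the ynoate isomerisation that leads to gamma-addition.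

Step 11
Reactants: 17 methyl (E)-3-alkoxybut-2-enoate
Product: 18 1-methoxy-1-(trimethylsilyloxy)-3-{[(E)-4-(tert-butyldimethylsilyloxy)-3-methylbut-2-en-1-yl]oxy}buta-1,3-diene (acetal geometry not defined)
Conditions: LiN(iPr)2, THF, -78 °C; TMSCl, -78 to 0 °C; pentane, filtration under argon, used crude
Reagents that add atoms: trimethylsilyl chloride, C[Si](C)(C)Cl
Why: Kinetic gamma-deprotonation of the E-configured beta-alkoxy enoate (its methyl group is cis to the ester) gives the extended enolate, which the hard electrophile TMSCl traps on oxygen as the vinylketene silyl acetal, and all operations stay at or below 0 °C so that the allyl vinyl ether unit does not rearrange.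

Step 12
Reactants: 11 (2R,3R)-5-(phenylsulfinyl)dihydropyranone; 18 vinylketene silyl acetal
Product: 22 (2R,3R)-3-(tert-butyldimethylsilyloxy)-2-[4-(tert-butyldimethylsilyloxy)phenyl]-7-{[(E)-4-(tert-butyldimethylsilyloxy)-3-methylbut-2-en-1-yl]oxy}-5-hydroxychroman-4-one, via cycloadduct 19 (not isolated), via dihydroarene ketal 20 (not isolated), via aryl trimethylsilyl ether 21 (not isolated)
Conditions: 18 (2.5 equiv), CH2Cl2 (1 M), no Lewis acid, -20 °C to rt; then 35 °C; then SiO2, moist CH2Cl2, rt
Reagents that add atoms: none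
Why: Proposed new method: three oxygen donors make the CH2 terminus of 18 (future C8) its nucleophilic end, while the C4 carbonyl and the sulfinyl group, both on C4a, make C8a the electrophilic end of 11, so a strongly asynchronous normal-demand [4+2] addition (in the stepwise limit a Mukaiyama-Michael attack on C8a and then closure of the sulfinyl enolate carbon C4a onto the silyloxycarbenium carbon C5) should form C8-C8a and C4a-C5 and close the six-membered carbocycle A as adduct 19. Suprafacial addition leaves the sulfinyl group on C4a cis to the hydrogen on C8a, the only beta hydrogen there is, so the crowded alpha-keto sulfoxide should lose PhSOH by thermal syn elimination at or slightly above room temperature to give 20, whose mixed acetal ionises at the more basic methoxy oxygen, loses methanol and a C8 proton and becomes aryl silyl ether 21, which moist silica cleaves to the hydrogen-bonded 5-OH of 22. The closest known reaction type is the cycloaddition of vinylketene acetals to halo- or sulfinylquinones, and of siloxydienes to 3-sulfinyl- or 3-acylchromones, followed by eliminative aromatisation, whereas a monocyclic 2,3-dihydropyran-4-one has not served as the two-carbon partner. No lasting stereocentre is made, since C4a, C5 and C8a all end up sp2, so facial and endo/exo selectivity and the configuration at sulfur do not matter, and C2 and C3 are kept because the medium holds neither base nor Lewis acid and C3-H is never enolised. The selectivity that is needed is regiochemical and is secured by the matched polarisation of the two partners, which turns the acetal carbon into C5 (free OH) and the alkoxy-bearing carbon into C7 (side-chain ether). Chemoselectivity rests on temperature and medium: at or below 35 °C the allyl vinyl ether units of 18 and 19 should not undergo Claisen rearrangement, and without a Lewis acid silyl transfer to the sulfoxide oxygen (Pummerer-type diversion) is avoided.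

Step 13
Reactants: 22 tris-TBS ether with free 5-OH
Product: 23 (2R,3R)-3,5-dihydroxy-7-{[(E)-4-hydroxy-3-methylbut-2-en-1-yl]oxy}-2-(4-hydroxyphenyl)chroman-4-one (target)
Conditions: HF·pyridine, pyridine, THF, 0 °C to rt
Reagents that add atoms: none
Why: Fluoride-driven cleavage of all three Si-O bonds in a weakly acidic buffered medium, which avoids the 4'-phenoxide that could open ring C at O1-C2 and epimerise C2 and C3, and which leaves the allyl aryl ether, the allylic alcohol and the alpha-hydroxy ketone alone.

**Compound list**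
1 | 4-hydroxybenzaldehyde | O=Cc1ccc(O)cc1 | starting material
2 | 4-(tert-butyldimethylsilyloxy)benzaldehyde | O=Cc1ccc(O[Si](C)(C)C(C)(C)C)cc1 | intermediate
3 | (tert-butyldimethylsilyloxy)acetic acid | CC(C)(C)[Si](C)(C)OCC(=O)O | starting material
4 | (S)-4-benzyloxazolidin-2-one | O=C1N[C@@H](Cc2ccccc2)CO1 | starting material
5 | (S)-4-benzyl-3-[(tert-butyldimethylsilyloxy)acetyl]oxazolidin-2-one | CC(C)(C)[Si](C)(C)OCC(=O)N1[C@@H](Cc2ccccc2)COC1=O | intermediate
6 | (S)-4-benzyl-3-{(2R,3R)-2-(TBS-oxy)-3-[4-(TBS-oxy)phenyl]-3-(TMS-oxy)propanoyl}oxazolidin-2-one | C[Si](C)(C)O[C@H](c1ccc(O[Si](C)(C)C(C)(C)C)cc1)[C@@H](O[Si](C)(C)C(C)(C)C)C(=O)N1[C@@H](Cc2ccccc2)COC1=O | intermediate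
7 | S-ethyl (2R,3R)-2-(TBS-oxy)-3-[4-(TBS-oxy)phenyl]-3-(TMS-oxy)propanethioate | C[Si](C)(C)O[C@H](c1ccc(O[Si](C)(C)C(C)(C)C)cc1)[C@@H](O[Si](C)(C)C(C)(C)C)C(=O)SCC | intermediate
8 | methyl phenyl sulfoxide (racemic) | CS(=O)c1ccccc1 | starting material
9 | (3R,4R)-3-(TBS-oxy)-4-[4-(TBS-oxy)phenyl]-1-(phenylsulfinyl)-4-(TMS-oxy)butan-2-one, both sulfur epimers | C[Si](C)(C)O[C@H](c1ccc(O[Si](C)(C)C(C)(C)C)cc1)[C@@H](O[Si](C)(C)C(C)(C)C)C(=O)CS(=O)c1ccccc1 | intermediate
10 | (4R,5R)-4-(TBS-oxy)-5-[4-(TBS-oxy)phenyl]-1-(dimethylamino)-2-(phenylsulfinyl)-5-(TMS-oxy)pent-1-en-3-one | C[Si](C)(C)O[C@H](c1ccc(O[Si](C)(C)C(C)(C)C)cc1)[C@@H](O[Si](C)(C)C(C)(C)C)C(=O)C(=CN(C)C)S(=O)c1ccccc1 | intermediate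
11 | (2R,3R)-3-(TBS-oxy)-2-[4-(TBS-oxy)phenyl]-5-(phenylsulfinyl)-2,3-dihydro-4H-pyran-4-one, both sulfur epimers | O=S(c1ccccc1)C1=CO[C@H](c2ccc(O[Si](C)(C)C(C)(C)C)cc2)[C@@H](O[Si](C)(C)C(C)(C)C)C1=O | intermediate
12 | prenyl acetate | CC(C)=CCOC(C)=O | starting material
13 | (E)-4-hydroxy-3-methylbut-2-en-1-yl acetate | C/C(=C\COC(C)=O)CO | intermediate
14 | (E)-4-(TBS-oxy)-3-methylbut-2-en-1-yl acetate | C/C(=C\COC(C)=O)CO[Si](C)(C)C(C)(C)C | intermediate
15 | (E)-4-(TBS-oxy)-3-methylbut-2-en-1-ol | C/C(=C\CO)CO[Si](C)(C)C(C)(C)C | intermediate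
16 | methyl but-2-ynoate | CC#CC(=O)OC | starting material
17 | methyl (E)-3-{[(E)-4-(TBS-oxy)-3-methylbut-2-en-1-yl]oxy}but-2-enoate | COC(=O)/C=C(\C)OC/C=C(\C)CO[Si](C)(C)C(C)(C)C | intermediate
18 | 1-methoxy-1-(TMS-oxy)-3-{[(E)-4-(TBS-oxy)-3-methylbut-2-en-1-yl]oxy}buta-1,3-diene | C=C(OC/C=C(\C)CO[Si](C)(C)C(C)(C)C)C=C(OC)O[Si](C)(C)C | intermediate
19 | (2R,3R)-3-(TBS-oxy)-2-[4-(TBS-oxy)phenyl]-5-methoxy-4a-(phenylsulfinyl)-5-(TMS-oxy)-7-(side-chain oxy)-2,3,4a,5,8,8a-hexahydro-4H-chromen-4-one, cis ring fusion, mixture at C4a, C5, C8a and S | O=S(c1ccccc1)C12C(OC)(O[Si](C)(C)C)C=C(OC/C=C(\C)CO[Si](C)(C)C(C)(C)C)CC1O[C@H](c1ccc(O[Si](C)(C)C(C)(C)C)cc1)[C@@H](O[Si](C)(C)C(C)(C)C)C2=O | intermediate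
20 | (2R,3R)-3-(TBS-oxy)-2-[4-(TBS-oxy)phenyl]-5-methoxy-5-(TMS-oxy)-7-(side-chain oxy)-2,3,5,8-tetrahydro-4H-chromen-4-one | COC1(O[Si](C)(C)C)C=C(OC/C=C(\C)CO[Si](C)(C)C(C)(C)C)CC2=C1C(=O)[C@H](O[Si](C)(C)C(C)(C)C)[C@@H](c1ccc(O[Si](C)(C)C(C)(C)C)cc1)O2 | intermediate
21 | 5-O-TMS ether of 22 | C/C(=C\COc1cc(O[Si](C)(C)C)c2c(c1)O[C@H](c1ccc(O[Si](C)(C)C(C)(C)C)cc1)[C@@H](O[Si](C)(C)C(C)(C)C)C2=O)CO[Si](C)(C)C(C)(C)C | intermediate
22 | (2R,3R)-3-(TBS-oxy)-2-[4-(TBS-oxy)phenyl]-7-{[(E)-4-(TBS-oxy)-3-methylbut-2-en-1-yl]oxy}-5-hydroxychroman-4-one | C/C(=C\COc1cc(O)c2c(c1)O[C@H](c1ccc(O[Si](C)(C)C(C)(C)C)cc1)[C@@H](O[Si](C)(C)C(C)(C)C)C2=O)CO[Si](C)(C)C(C)(C)C | intermediate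
23 | (2R,3R)-3,5-dihydroxy-7-{[(E)-4-hydroxy-3-methylbut-2-en-1-yl]oxy}-2-(4-hydroxyphenyl)chroman-4-one | C/C(=C\COc1cc(O)c2c(c1)O[C@H](c1ccc(O)cc1)[C@@H](O)C2=O)CO | target

**Step count:** 13 steps in total. The longest linear sequence is 7 steps (1, 3, 4, 5, 6, 12, 13). The branches through step 2 and through steps 7 to 11 are equally long.

**Steps most likely to fail**

**Risk 1, step 12.** The push-pull C4a=C8a bond may be too weak an acceptor at the temperatures the diene tolerates. Hydrolysis or Claisen rearrangement of the diene would then outrun addition. The reaction may also stop after the first C-C bond, and ring C could then open by beta-elimination of O1.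

The fallback uses known chemistry, gives up the annulation and places the side chain on a preformed ring A. It sets out from 15. A Mitsunobu etherification (PPh3, diisopropyl azodicarboxylate, THF, 0 °C) is run with purchased (2R,3R)-aromadendrin. Its 7-OH is the most acidic hydroxyl, because the 5-OH is chelated, the 4'-OH is less acidic and the 3-OH is an alcohol. This should give 7-O-[(E)-4-(tert-butyldimethylsilyloxy)-3-methylbut-2-en-1-yl]aromadendrin F1. The conditions of step 13 then bring the sequence back to the route at 23.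

**Risk 2, step 3.** The alpha-silyloxy group may disturb the chelated enolate, with erosion of anti and facial selectivity. Slow silyl transfer with the electron-rich aldehyde may leave the aldol addition reversible.

The fallback builds ring C by cycloaddition and oxygenates C3 afterwards. It sets out from 2.
- (S)-1,1'-bi-2-naphthol/Ti(OiPr)4 catalyses the hetero-Diels-Alder reaction of 2 with (E)-1-methoxy-3-(trimethylsilyloxy)buta-1,3-diene (4 Å sieves, Et2O, -20 °C, TFA work-up). Attack on the Si face of the aldehyde should give (S)-2-[4-(tert-butyldimethylsilyloxy)phenyl]-2,3-dihydro-4H-pyran-4-one F2.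
- Deprotonation at C3 with LiN(SiMe3)2 at -78 °C is followed by Davis oxidation with 3-phenyl-2-(phenylsulfonyl)oxaziridine. The oxidant approaches anti to the pseudoequatorial aryl group and should give (2R,3R)-2-[4-(tert-butyldimethylsilyloxy)phenyl]-3-hydroxy-2,3-dihydro-4H-pyran-4-one F3.
- TBSOTf and 2,6-lutidine give (2R,3R)-3-(tert-butyldimethylsilyloxy)-2-[4-(tert-butyldimethylsilyloxy)phenyl]-2,3-dihydro-4H-pyran-4-one F4.
- PhSCl in CH2Cl2 and then Et3N (addition to the enol ether double bond, then loss of HCl) give (2R,3R)-3-(tert-butyldimethylsilyloxy)-2-[4-(tert-butyldimethylsilyloxy)phenyl]-5-(phenylthio)-2,3-dihydro-4H-pyran-4-one F5.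
- One equivalent of mCPBA at -78 °C brings the sequence back to the route at 11.

**Risk 3, step 10.** Phosphine-induced isomerisation of the ynoate, followed by gamma-addition or oligomerisation, may outrun beta-addition of the alcohol.

The fallback replaces conjugate addition to an alkyne by addition-elimination on a vinyl halide. It sets out from 15, which is converted into its sodium alkoxide (NaH, THF, 0 °C). The alkoxide is treated with purchased methyl (E)-3-chlorobut-2-enoate. This comes back to the route at 17 without any new compound.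

**Further compounds**
F1 | step 12 | 7-O-[(E)-4-(tert-butyldimethylsilyloxy)-3-methylbut-2-en-1-yl]aromadendrin | C/C(=C\COc1cc(O)c2c(c1)O[C@H](c1ccc(O)cc1)[C@@H](O)C2=O)CO[Si](C)(C)C(C)(C)C
F2 | step 3 | (S)-2-[4-(tert-butyldimethylsilyloxy)phenyl]-2,3-dihydro-4H-pyran-4-one | O=C1C=CO[C@H](c2ccc(O[Si](C)(C)C(C)(C)C)cc2)C1
F3 | step 3 | (2R,3R)-2-[4-(tert-butyldimethylsilyloxy)phenyl]-3-hydroxy-2,3-dihydro-4H-pyran-4-one | C1=CO[C@H](c2ccc(O[Si](C)(C)C(C)(C)C)cc2)[C@@H](O)C1=O
F4 | step 3 | (2R,3R)-3-(tert-butyldimethylsilyloxy)-2-[4-(tert-butyldimethylsilyloxy)phenyl]-2,3-dihydro-4H-pyran-4-one | C1=CO[C@H](c2ccc(O[Si](C)(C)C(C)(C)C)cc2)[C@@H](O[Si](C)(C)C(C)(C)C)C1=O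
F5 | step 3 | (2R,3R)-3-(tert-butyldimethylsilyloxy)-2-[4-(tert-butyldimethylsilyloxy)phenyl]-5-(phenylthio)-2,3-dihydro-4H-pyran-4-one | c1ccccc1SC1=CO[C@H](c2ccc(O[Si](C)(C)C(C)(C)C)cc2)[C@@H](O[Si](C)(C)C(C)(C)C)C1=O
F0 | step 10 | none | none
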